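**Plan**

- Retrosynthesis: the O7–C6 bond of ring B is cut first (reductive oxa-cyclisation of a C6 aryl ketone onto the C8 oxygen). The C6 ketone goes back to an exocyclic arylidene on C5, and the O3–C2 bond of ring A to a benzylic epoxide. This leaves the two-fold symmetric (E,E)-2,3-bis(arylidene)butane-1,4-diol, cut at both C=C bonds into two veratraldehydes and dimethyl succinate.
- Forward: a double Stobbe condensation joins the three components into the whole carbon skeleton. One arylidene arm is epoxidised and closes ring A (O3, C2, C1, C5, C4); the other arm becomes the C6 ketone; ring B (O7, C6, C5, C1, C8) is closed last.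
- Stereochemistry: C1 and C2 come from a Sharpless epoxidation followed by invertive epoxide opening, C5 from an alkoxide-directed hydroboration, and C6 from hydride delivery to the convex face of a bicyclic oxocarbenium ion.
- Feature used by the key step: on ring A the CH2O arm on C1 and the C6 carbonyl on C5 are cis and 1,4-related, so O7 can only close a cis-fused 3,7-dioxabicyclo[3.3.0]octane oxocarbenium ion (O7=C6). Only its convex face (the side of H-5 and the C1 hydroxyl) is open, which forces the C6 aryl group endo, the epimer that acid equilibration would not give.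

Key step: step 8

Assumption: atoms are numbered as in 3,7-dioxabicyclo[3.3.0]octane (C1 carries OH, C2 and C6 carry the aryl groups); the given SMILES is read as (1S,2R,5R,6R), with the C2 aryl exo (cis to the C1 hydroxyl) and the C6 aryl endo. Ar = 3,4-dimethoxyphenyl.

**Step 1**
Reactants: 1 veratraldehyde (3,4-dimethoxybenzaldehyde, 2.2 equiv); 2 dimethyl succinate
Product: 4 (2E,3E)-2,3-bis(3,4-dimethoxybenzylidene)butanedioic acid, via mono-arylidene half-ester 3 (not isolated)
Conditions: KOtBu (4.5 equiv), t-BuOH, reflux; then aq. HCl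
Reagents that add atoms: none
Why: Stobbe condensation run twice in one flask: the succinate enolate adds to the aldehyde, the alkoxide lactonises onto the distal ester and base-induced ring opening gives the (E)-arylidene carboxylate 3, and repetition at the remaining CH2 should give the (E,E)-diacid, each aryl group ending trans to the carboxyl group on its own double bond.

**Step 2**
Reactants: 4 (2E,3E)-2,3-bis(3,4-dimethoxybenzylidene)butanedioic acid
Product: 5 dimethyl (2E,3E)-2,3-bis(3,4-dimethoxybenzylidene)butanedioate
Conditions: MeI (2.5 equiv), K2CO3, DMF, rt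
Reagents that add atoms: iodomethane, CI
Why: SN2 O-alkylation of the two carboxylates; the non-acidic conditions avoid the acid-induced cyclisation of the electron-rich diene to an aryldihydronaphthalene.

**Step 3**
Reactants: 5 dimethyl (2E,3E)-2,3-bis(3,4-dimethoxybenzylidene)butanedioate
Product: 6 (2E,3E)-2,3-bis(3,4-dimethoxybenzylidene)butane-1,4-diol
Conditions: iBu2AlH (5 equiv), CH2Cl2, −78 → 0 °C; aq. potassium sodium tartrate
Reagents that add atoms: none
Why: 1,2-reduction of the conjugated esters by the aluminium hydride should give the bis-allylic diol without touching the C=C bonds or their geometry.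

**Step 4**
Reactants: 6 (2E,3E)-2,3-bis(3,4-dimethoxybenzylidene)butane-1,4-diol
Product: 8 (2R,3S,4Z)-2-(3,4-dimethoxyphenyl)-4-(3,4-dimethoxybenzylidene)-3-(hydroxymethyl)oxolan-3-ol, via epoxy alcohol 7 (not isolated)
Conditions: Ti(OiPr)4 (1.0 equiv), L-(+)-diethyl tartrate (1.2 equiv), tBuOOH (1.05 equiv, anhydrous), 4 Å molecular sieves, CH2Cl2, −25 °C; then warm to 0 °C; NaOH/brine work-up
Reagents that add atoms: tert-butyl hydroperoxide, CC(C)(C)OO
Why: Sharpless asymmetric epoxidation of one of the two homotopic allylic alcohol units under L-(+)-tartrate control should give the (2S,3S)-epoxy alcohol 7, whose electron-rich benzylic carbon is then opened in the flask by the hydroxymethyl group of the other arm (titanium-assisted 5-endo epoxide opening with inversion), closing ring A and setting the future C1 (S, tertiary alcohol) and C2 (R, aryl cis to the hydroxyl).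

**Step 5**
Reactants: 8 (2R,3S,4Z)-2-(3,4-dimethoxyphenyl)-4-(3,4-dimethoxybenzylidene)-3-(hydroxymethyl)oxolan-3-ol
Product: 9 (2R,3S,4Z)-2-(3,4-dimethoxyphenyl)-4-(3,4-dimethoxybenzylidene)-3-[(triethylsilyloxy)methyl]oxolan-3-ol
Conditions: Et3SiCl (1.1 equiv), imidazole, CH2Cl2, −20 → 0 °C
Reagents that add atoms: chlorotriethylsilane, CC[Si](Cl)(CC)CC
Why: selective silylation of the primary over the tertiary hydroxyl; the silyl ether keeps the future O7 from closing onto C6 before step 8, stops it from directing the hydroboration to the wrong face, and is expelled in the key step.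

**Step 6**
Reactants: 9 (2R,3S,4Z)-2-(3,4-dimethoxyphenyl)-4-(3,4-dimethoxybenzylidene)-3-[(triethylsilyloxy)methyl]oxolan-3-ol
Product: 11 (2R,3S,4R)-2-(3,4-dimethoxyphenyl)-4-[(R)-(3,4-dimethoxyphenyl)(hydroxy)methyl]-3-[(triethylsilyloxy)methyl]oxolan-3-ol, via cyclic alkoxyborane 10 (not isolated)
Conditions: BH3·THF (3 equiv), THF, 0 °C → rt; then 3 M NaOH, 30% H2O2, 0 °C
Reagents that add atoms: hydrogen peroxide, OO
Why: hydroboration–oxidation: boron should add to the less substituted benzylic carbon and hydrogen to the ring carbon, both from the face of the tertiary oxygen (delivery through the alkoxyborane 10, which is also the face away from the bulky CH2OSiEt3 group), so that the new C–H bond at the future C5 is cis to the hydroxyl; the C–B bond is oxidised with retention.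

**Step 7**
Reactants: 11 (2R,3S,4R)-2-(3,4-dimethoxyphenyl)-4-[(R)-(3,4-dimethoxyphenyl)(hydroxy)methyl]-3-[(triethylsilyloxy)methyl]oxolan-3-ol
Product: 12 [(3S,4S,5R)-5-(3,4-dimethoxyphenyl)-4-hydroxy-4-[(triethylsilyloxy)methyl]oxolan-3-yl](3,4-dimethoxyphenyl)methanone
Conditions: Dess–Martin periodinane (1.3 equiv), CH2Cl2, 0 °C → rt
Reagents that add atoms: none
Why: Dess–Martin oxidation of the secondary benzylic alcohol to the aryl ketone; the tertiary alcohol and the silyl ether are inert and the near-neutral conditions should not epimerise the centre α to the new ketone.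

**Step 8**
Reactants: 12 [(3S,4S,5R)-5-(3,4-dimethoxyphenyl)-4-hydroxy-4-[(triethylsilyloxy)methyl]oxolan-3-yl](3,4-dimethoxyphenyl)methanone
Product: 14 (+)-gmelinol, (1S,2R,5R,6R)-2,6-bis(3,4-dimethoxyphenyl)-3,7-dioxabicyclo[3.3.0]octan-1-ol, via oxocarbenium triflate 13 (not isolated)
Conditions: Et3SiH (3 equiv), TMSOTf (0.3 equiv), CH2Cl2, −78 → −40 °C; then Et3N, sat. NaHCO3
Reagents that add atoms: none
Why: The silyl triflate activates the C6 ketone, the oxygen of the CH2OSiEt3 arm attacks it (5-exo-trig, ring B), and loss of both silyl groups as disiloxane gives the cis-fused oxocarbenium ion 13, which Et3SiH reduces. The closest known reaction type is the reductive etherification of silyloxy ketones and the Et3SiH/Lewis acid reduction of 2-aryl lactols used for C-aryl glycosides and endo-aryl furofuran lignans. Ring B can only close cis on ring A, so any C5 epimer stays open and is not carried into the product. The new stereocentre C6 is controlled by the bicyclic skeleton: hydride adds to the convex face (the side of H-5 and the C1 hydroxyl), which places H-6 exo and the aryl group endo, giving (6R). The step needs kinetic control, because the endo aryl ether is the less stable epimer and the product can ionise at C6; the low temperature, the substoichiometric acid and the excess silane secure this and also limit ionic hydrogenolysis of the two benzylic C–O bonds. The free tertiary hydroxyl on C1 cannot compete as a nucleophile, since it would have to form a four-membered ring.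

**Compound list**

1 | veratraldehyde (3,4-dimethoxybenzaldehyde) | COc1ccc(C=O)cc1OC | starting material
2 | dimethyl succinate | COC(=O)CCC(=O)OC | starting material
3 | (E)-4-(3,4-dimethoxyphenyl)-3-(methoxycarbonyl)but-3-enoic acid (not isolated) | COc1ccc(/C=C(/C(=O)OC)CC(=O)O)cc1OC | intermediate
4 | (2E,3E)-2,3-bis(3,4-dimethoxybenzylidene)butanedioic acid | COc1ccc(/C=C(/C(=O)O)\C(C(=O)O)=C/c2ccc(OC)c(OC)c2)cc1OC | intermediate
5 | dimethyl (2E,3E)-2,3-bis(3,4-dimethoxybenzylidene)butanedioate | COc1ccc(/C=C(/C(=O)OC)\C(C(=O)OC)=C/c2ccc(OC)c(OC)c2)cc1OC | intermediate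
6 | (2E,3E)-2,3-bis(3,4-dimethoxybenzylidene)butane-1,4-diol | COc1ccc(/C=C(/CO)\C(CO)=C/c2ccc(OC)c(OC)c2)cc1OC | intermediate
7 | [(2S,3S)-3-(3,4-dimethoxyphenyl)-2-[(Z)-1-(3,4-dimethoxyphenyl)-3-hydroxyprop-1-en-2-yl]oxiran-2-yl]methanol (not isolated) | COc1ccc([C@@H]2O[C@]2(CO)\C(CO)=C/c3ccc(OC)c(OC)c3)cc1OC | intermediate
8 | (2R,3S,4Z)-2-(3,4-dimethoxyphenyl)-4-(3,4-dimethoxybenzylidene)-3-(hydroxymethyl)oxolan-3-ol | COc1ccc([C@H]2OC/C(=C/c3ccc(OC)c(OC)c3)[C@]2(O)CO)cc1OC | intermediate
9 | (2R,3S,4Z)-2-(3,4-dimethoxyphenyl)-4-(3,4-dimethoxybenzylidene)-3-[(triethylsilyloxy)methyl]oxolan-3-ol | COc1ccc([C@H]2OC/C(=C/c3ccc(OC)c(OC)c3)[C@]2(O)CO[Si](CC)(CC)CC)cc1OC | intermediate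
10 | cyclic alkoxyborane: 1,2-oxaborolane fused to ring A, boron on the benzylic carbon and bound to the tertiary oxygen (not isolated) | COc1ccc([C@H]2OC[C@@H]3[C@H](c4ccc(OC)c(OC)c4)BO[C@@]23CO[Si](CC)(CC)CC)cc1OC | intermediate
11 | (2R,3S,4R)-2-(3,4-dimethoxyphenyl)-4-[(R)-(3,4-dimethoxyphenyl)(hydroxy)methyl]-3-[(triethylsilyloxy)methyl]oxolan-3-ol | COc1ccc([C@H]2OC[C@H]([C@@H](O)c3ccc(OC)c(OC)c3)[C@]2(O)CO[Si](CC)(CC)CC)cc1OC | intermediate
12 | [(3S,4S,5R)-5-(3,4-dimethoxyphenyl)-4-hydroxy-4-[(triethylsilyloxy)methyl]oxolan-3-yl](3,4-dimethoxyphenyl)methanone | COc1ccc([C@H]2OC[C@H](C(=O)c3ccc(OC)c(OC)c3)[C@]2(O)CO[Si](CC)(CC)CC)cc1OC | intermediate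
13 | cis-fused 3,7-dioxabicyclo[3.3.0]octane oxocarbenium ion (O7=C6, aryl on C6), triflate salt (not isolated) | COc1ccc([C@H]2OC[C@@H]3C(c4ccc(OC)c(OC)c4)=[O+]C[C@]23O)cc1OC.[O-]S(=O)(=O)C(F)(F)F | intermediate
14 | (+)-gmelinol, (1S,2R,5R,6R)-2,6-bis(3,4-dimethoxyphenyl)-3,7-dioxabicyclo[3.3.0]octan-1-ol | COc1ccc([C@H]2OC[C@@H]3[C@H](c4ccc(OC)c(OC)c4)OC[C@]23O)cc1OC | target

**Step count and risks**

Total step count: 8. Longest linear sequence: 8 steps (from 1 and 2 to 14).

Steps most likely to fail:

1. Step 4. The one-pot epoxidation–cyclisation may suffer from epoxidation of both arms, from opening of the vinylic aryl epoxide at the wrong carbon, or from loss of configuration at the benzylic carbon through a cation. Fallback, from 6 back to 8: the two arms are first told apart by protection. One hydroxymethyl group is silylated (NaH, 1 equiv; TBSCl, THF) to give the mono-silyl ether F1. Epoxidation of the remaining free allylic alcohol under the same tartrate control gives the epoxy alcohol F2, which is isolated cold on base-washed silica. Bu4NF then removes the silyl group, and the liberated alkoxide should close ring A by SN2 opening at the benzylic carbon under basic, non-ionising conditions, giving 8.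

2. Step 6. Hydroboration may place boron on the ring carbon or deliver hydrogen to the wrong face of the future C5. Fallback, from 9 back to 11: the tertiary hydroxyl is used as a covalent tether. Silylation (HMe2SiCl, Et3N, DMAP) gives the dimethylsilyl ether F3. Intramolecular hydrosilylation catalysed by Pt2[(CH2=CHSiMe2)2O]3 should form the five-membered oxasilolane F4, with silicon on the benzylic carbon and hydrogen delivered to C5 from the face of the C1 oxygen. Oxidation of the C–Si bond with retention (H2O2, KHCO3, MeOH/THF) returns to 11; the primary silyl ether is put back as in step 5 if it is lost.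

3. Step 8. Acid-mediated ring opening may erode the configuration at C6, or ionic hydrogenolysis may cleave the benzylic C–O bonds. Fallback, from 12 to 14: C6 is set without a carbocation. HF·pyridine removes the silyl group and the hydroxy ketone closes to the lactol F5. Dehydration (MsCl, Et3N) gives the cyclic enol ether F6 with a C5=C6 double bond in ring B. Hydroxyl-directed hydrogenation ([Ir(cod)(PCy3)(py)]PF6, H2, CH2Cl2) should add both hydrogens from the face of the C1 hydroxyl, the convex face, which gives the cis ring fusion and the endo aryl group of 14.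

**Further compounds**

F1 | step 4 | (2E,3E)-2,3-bis(3,4-dimethoxybenzylidene)-4-(tert-butyldimethylsilyloxy)butan-1-ol | COc1ccc(/C=C(/CO)\C(CO[Si](C)(C)C(C)(C)C)=C/c2ccc(OC)c(OC)c2)cc1OC
F2 | step 4 | [(2S,3S)-2-[(Z)-3-(tert-butyldimethylsilyloxy)-1-(3,4-dimethoxyphenyl)prop-1-en-2-yl]-3-(3,4-dimethoxyphenyl)oxiran-2-yl]methanol | COc1ccc([C@@H]2O[C@]2(CO)\C(CO[Si](C)(C)C(C)(C)C)=C/c3ccc(OC)c(OC)c3)cc1OC
F3 | step 6 | dimethylsilyl ether of the tertiary hydroxyl of 9 | COc1ccc([C@H]2OC/C(=C/c3ccc(OC)c(OC)c3)[C@]2(O[SiH](C)C)CO[Si](CC)(CC)CC)cc1OC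
F4 | step 6 | oxasilolane fused to ring A (SiMe2 on the benzylic carbon and on the tertiary oxygen) | COc1ccc([C@H]2OC[C@@H]3[C@H](c4ccc(OC)c(OC)c4)[Si](C)(C)O[C@@]23CO[Si](CC)(CC)CC)cc1OC
F5 | step 8 | (1S,2R,5S)-2,6-bis(3,4-dimethoxyphenyl)-3,7-dioxabicyclo[3.3.0]octane-1,6-diol (lactol, both configurations at C6) | COc1ccc([C@H]2OC[C@@H]3C(O)(c4ccc(OC)c(OC)c4)OC[C@]23O)cc1OC
F6 | step 8 | (1S,2R)-2,6-bis(3,4-dimethoxyphenyl)-3,7-dioxabicyclo[3.3.0]oct-5-en-1-ol | COc1ccc([C@H]2OCC3=C(c4ccc(OC)c(OC)c4)OC[C@]23O)cc1OC
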